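**Retrosynthetic overview**

1. Target ⇒ C9‑vinyl decalin angelate + (Z)‑3‑iodobut‑2‑enoic acid (hydroboration/B‑alkyl Suzuki makes C12–C13 and brings in the 13Z acid); angelate ⇐ C19 alcohol + angelic acid.
2. C4 quaternary centre (4α‑CH3, 4β‑CH2O) ⇐ C4 ketone, through an ethylidene spiro‑epoxide and a Lewis‑acid 1,2‑methyl shift (Meinwald/semipinacol type). This is the pivotal step; the angular methyl steers it.
3. The C4 ketone is the carbonyl of 3‑methylcyclohex‑2‑enone, which is ring A; ring B ⇐ intramolecular dienamine Michael closure C9→C10 (sets C9 and C10; C5 by equilibration).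
4. Cyclisation substrate ⇐ α‑alkylation of 3‑methylcyclohex‑2‑enone with the bromide of (Z)‑3‑methylpent‑2‑en‑4‑yn‑1‑ol, then anti‑Markovnikov alkyne hydration.
5. Ring order: ring A is bought, ring B is closed onto it; C4, the ester and the side chain follow.

Convention used below: decalin compounds carry labdane numbering (ring A = C1–C5, C10; ring B = C5–C10; C20 = angular methyl on C10; C19 = the carbon that becomes CH2O on C4); β = the face of C20, α = the opposite face.

**Route**

Step 1
Reactants: 1 (2Z)-3-methylpent-2-en-4-yn-1-ol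
Product: 2 (3Z)-5-bromo-3-methylpent-3-en-1-yne
Conditions: PBr3 (0.4 equiv), Et2O, −20 to 0 °C
Reagents that add atoms: phosphorus tribromide, BrP(Br)Br
Why: SN2 bromination of the primary allylic alcohol through its phosphite ester, which leaves the Z‑trisubstituted double bond untouched; no stereocentre is formed.

Step 2
Reactants: 3 3-methylcyclohex-2-en-1-one; 2 (3Z)-5-bromo-3-methylpent-3-en-1-yne
Product: 4 3-methyl-2-[(2Z)-3-methylpent-2-en-4-yn-1-yl]cyclohex-2-en-1-one
Conditions: t-BuOK, t-BuOH/THF, 0 °C to rt (3 in twofold excess)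
Reagents that add atoms: none
Why: α‑alkylation of the thermodynamic (extended) dienolate of a β‑methyl enone by a reactive allylic bromide (SN2), the first‑formed deconjugated ketone returning to the conjugated enone under the base; the Z geometry is carried over and no stereocentre is formed.

Step 3
Reactants: 4 3-methyl-2-[(2Z)-3-methylpent-2-en-4-yn-1-yl]cyclohex-2-en-1-one
Product: 5 (3Z)-3-methyl-5-(2-methyl-6-oxocyclohex-1-en-1-yl)pent-3-enal
Conditions: [CpRu(NCMe)(2-Ph2P-6-tBu-C5H3N)2]PF6 (3 mol %), H2O, acetone, 60 °C
Reagents that add atoms: water, O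
Why: ruthenium‑vinylidene (anti‑Markovnikov) hydration of the terminal alkyne gives the β,γ‑unsaturated aldehyde directly, the enone and the trisubstituted alkene being inert, so the Z geometry needed for ring closure is kept; no stereocentre is formed.

Step 4
Reactants: 5 (3Z)-3-methyl-5-(2-methyl-6-oxocyclohex-1-en-1-yl)pent-3-enal
Product: 6 trans-fused keto aldehyde (4-oxo; Δ7; 5α-H; 9β-CHO; 10β-CH3)
Conditions: 9-amino-9-deoxy-epi-quinine or 9-amino-9-deoxy-epi-quinidine (20 mol %; the pseudo-enantiomer that gives the required C10 configuration), CF3CO2H (40 mol %), toluene, 25 °C; then H2O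
Reagents that add atoms: none
Why: Proposed new method: amine‑catalysed enantioselective intramolecular dienamine Michael ring closure onto a fully substituted enone β‑carbon, in which the primary amine condenses with the unhindered aldehyde to the (1E,3Z)‑dienamine whose α‑carbon (C9) is the only nucleophilic site that can reach C10 through a six‑membered transition state (γ‑attack would give a cyclobutane), while the protonated quinuclidine hydrogen‑bonds the enone carbonyl and fixes the face of C10 that is attacked (sets C10), the enamine carbon C11 lies anti to C5 and away from ring A so that CHO ends cis to the angular methyl (sets C9), and ketonisation gives mainly the trans ring fusion at C5 (any cis epimer converges in step 5); the closest known reaction types are the amine‑catalysed asymmetric intramolecular Michael addition of aldehydes to enones and cinchona primary‑amine activation of β‑substituted cyclic enones, and one calibration run settles the choice of pseudo‑enantiomer.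

Step 5
Reactants: 6 trans-fused keto aldehyde
Product: 7 vinyl ketone (4-oxo; Δ7; 5α-H; 9β-vinyl; 10β-CH3)
Conditions: Ph3PCH3Br, KN(SiMe3)2, THF, −78 to 0 °C; then NaOMe (0.2 equiv), MeOH, rt
Reagents that add atoms: methyltriphenylphosphonium bromide, C[P+](c1ccccc1)(c1ccccc1)c1ccccc1.[Br-]
Why: Wittig methylenation is selective for the aldehyde over the hindered ring ketone and at −78 °C outruns enolisation at C9, after which catalytic methoxide equilibrates C5 (α to the ketone) to the more stable trans‑fused ketone; C9 is no longer epimerisable and no new stereocentre is formed.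

Step 6
Reactants: 7 vinyl ketone
Product: 8 spiro-epoxide at C4 (oxirane O β and axial; oxirane CH(CH3) α)
Conditions: Ph2S(Et)BF4, LiN(iPr)2, DME, −78 to −40 °C
Reagents that add atoms: ethyldiphenylsulfonium tetrafluoroborate, CC[S+](c1ccccc1)c1ccccc1.F[B-](F)(F)F
Why: Corey–Chaykovsky‑type epoxidation with an unstabilised sulfonium ethylide adds irreversibly to the C4 ketone from the α face, because the axial β trajectory is blocked by the syn‑axial angular methyl, so the new C–C bond is α and the oxirane oxygen β (sets the C4–O configuration; the oxirane CH centre is lost in step 7).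

Step 7
Reactants: 8 spiro-epoxide at C4
Product: 10 19-alcohol (4α-CH3; 4β-CH2OH; 9β-vinyl), via quaternary aldehyde 9 (not isolated)
Conditions: MeAl(OC6H2-4-Br-2,6-tBu2)2 (20 mol %), CH2Cl2, −78 to −20 °C; then NaBH4, MeOH, 0 °C
Reagents that add atoms: none
Why: Meinwald (semipinacol‑type) rearrangement in which the bulky aluminium Lewis acid ionises the tertiary C4–O bond and the methyl group on C19 makes a 1,2‑shift to C4 on the face opposite the departing oxygen (this type of bulky aluminium aryloxide favours alkyl over hydride shift in trisubstituted epoxides), so C19 becomes the aldehyde and C4 is set as 4α‑CH3/4β‑CHO, which NaBH4 reduces in the same flask.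

Step 8
Reactants: 10 19-alcohol; 11 angelic acid [(2Z)-2-methylbut-2-enoic acid]
Product: 13 19-angelate of the vinyl decalin, via mixed anhydride 12 (not isolated)
Conditions: 2,4,6-Cl3C6H2COCl, Et3N, toluene, rt; then 10, 80 °C
Reagents that add atoms: none
Why: Yamaguchi‑type mixed‑anhydride esterification run without DMAP, so the Z (angelate) geometry is not isomerised to tiglate, the neopentyl primary alcohol attacking the less hindered angeloyl carbonyl; no stereocentre is touched.

Step 9
Reactants: 14 but-2-ynoic acid
Product: 15 (2Z)-3-iodobut-2-enoic acid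
Conditions: NaI, AcOH, 115 °C
Reagents that add atoms: sodium iodide, [Na+].[I-]
Why: hydroiodination of the ynoic acid (conjugate addition of iodide, then anti protonation) gives the Z‑β‑iodo acid selectively.

Step 10
Reactants: 13 19-angelate of the vinyl decalin; 15 (2Z)-3-iodobut-2-enoic acid
Product: 17 (4S,5R,9S,10R)-19-angeloyloxylabda-7,13Z-dien-15-oic acid (target), via alkylborane 16 (not isolated)
Conditions: 9-BBN-H, THF, 0 °C to rt; then 15, PdCl2(dppf) (5 mol %), AsPh3, Cs2CO3, DMF/H2O, rt; work-up at pH 3
Reagents that add atoms: none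
Why: 9‑BBN hydroborates only the monosubstituted vinyl group (anti‑Markovnikov, boron on C12), and the B‑alkyl Suzuki–Miyaura coupling with the Z‑iodo acid (as its carboxylate) proceeds with retention to give the 13Z acid, the angelate surviving the mild carbonate base.

**Compound list**

1 | (2Z)-3-methylpent-2-en-4-yn-1-ol | C#C/C(C)=C\CO | starting material
2 | (3Z)-5-bromo-3-methylpent-3-en-1-yne | C#C/C(C)=C\CBr | intermediate
3 | 3-methylcyclohex-2-en-1-one | CC1=CC(=O)CCC1 | starting material
4 | 3-methyl-2-[(2Z)-3-methylpent-2-en-4-yn-1-yl]cyclohex-2-en-1-one | CC1=C(C/C=C(C)\C#C)C(=O)CCC1 | intermediate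
5 | (3Z)-3-methyl-5-(2-methyl-6-oxocyclohex-1-en-1-yl)pent-3-enal | CC1=C(C/C=C(C)\CC=O)C(=O)CCC1 | intermediate
6 | 2,8a-dimethyl-5-oxo-1,4,4a,5,6,7,8,8a-octahydronaphthalene-1-carbaldehyde; labdane numbering: 4-oxo; Δ7; 5α-H; 9β-CHO; 10β-CH3 (trans-fused; CHO cis to the angular methyl) | O=C1CCC[C@]2(C)[C@@H](C=O)C(C)=CC[C@@H]12 | intermediate
7 | 5-ethenyl-4a,6-dimethyl-3,4,4a,5,8,8a-hexahydronaphthalen-1(2H)-one; 4-oxo; Δ7; 5α-H; 9β-vinyl; 10β-CH3 | O=C1CCC[C@]2(C)[C@@H](C=C)C(C)=CC[C@@H]12 | intermediate
8 | spiro-epoxide of 7 at C4: oxirane oxygen on the β face (axial); oxirane CH(CH3) carbon (C19) on the α face; major epimer at the oxirane CH drawn (both epimers converge) | C[C@@H]1O[C@]12CCC[C@]3(C)[C@@H](C=C)C(C)=CC[C@@H]23 | intermediate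
9 | 19-aldehyde: 4α-methyl-4β-formyl; Δ7; 5α-H; 9β-vinyl; 10β-CH3 | O=C[C@@]1(C)CCC[C@]2(C)[C@@H](C=C)C(C)=CC[C@@H]12 | intermediate (not isolated)
10 | 19-alcohol: (5-ethenyl-1,4a,6-trimethyl-1,2,3,4,4a,5,8,8a-octahydronaphthalen-1-yl)methanol; 4α-CH3; 4β-CH2OH (axial; cis to the angular methyl); 5α-H; 9β-vinyl | OC[C@@]1(C)CCC[C@]2(C)[C@@H](C=C)C(C)=CC[C@@H]12 | intermediate
11 | angelic acid; (2Z)-2-methylbut-2-enoic acid | C/C=C(/C)C(=O)O | starting material
12 | angelic 2,4,6-trichlorobenzoic anhydride | C/C=C(/C)C(=O)OC(=O)c1c(Cl)cc(Cl)cc1Cl | intermediate (not isolated)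
13 | 19-angelate of 10 (9β-vinyl; Δ7) | C/C=C(/C)C(=O)OC[C@@]1(C)CCC[C@]2(C)[C@@H](C=C)C(C)=CC[C@@H]12 | intermediate
14 | but-2-ynoic acid | CC#CC(=O)O | starting material
15 | (2Z)-3-iodobut-2-enoic acid | I/C(C)=C\C(=O)O | intermediate
16 | B-alkyl-9-BBN adduct of 13 (boron on C12) | C/C=C(/C)C(=O)OC[C@@]1(C)CCC[C@]2(C)[C@@H](CCB3C4CCCC3CCC4)C(C)=CC[C@@H]12 | intermediate (not isolated)
17 | (4S,5R,9S,10R)-19-[(2Z)-2-methylbut-2-enoyloxy]labda-7,13Z-dien-15-oic acid | C/C=C(/C)C(=O)OC[C@@]1(C)CCC[C@]2(C)[C@@H](CC/C(C)=C\C(=O)O)C(C)=CC[C@@H]12 | target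

**Step count and risks**

Total step count: 10. Longest linear sequence: 9 (steps 1–8 and 10; step 9 is a one‑step side branch).

The three steps most likely to fail:

Step 4, the proposed ring closure. The acceptor carbon is fully substituted and may be too unreactive towards a dienamine. Amine/acid equilibration can also leak into the cross‑conjugated dienamine (exocyclic‑methylene isomer) or epimerise C9 of the product, and the sense and level of induction are untested. The fallback uses known chemistry: it sets out from 5 and changes both the activation mode and the source of chirality. Aldehyde 5 is silylated (t‑BuMe2SiOTf, Et3N, CH2Cl2, −78 °C) to the silyl dienol ether F1. TiCl4 in CH2Cl2 at −78 °C then effects an intramolecular Mukaiyama–Michael addition, a known way to make quaternary carbons on β,β‑disubstituted enones, and gives the racemic keto aldehyde F2. F2 is resolved by condensation with (1R,2R)‑N,N'‑dimethyl‑1,2‑diphenylethane‑1,2‑diamine, chromatographic separation of the two imidazolidines, and mild aqueous acid hydrolysis of the aminal F3 that carries the wanted enantiomer. This comes back to the route at 6, with half of the material lost.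

Step 7, the 1,2‑methyl shift. Methyl is the poorest alkyl migrator, so hydride shift (to a 4‑acetyl compound) or elimination to an allylic alcohol may compete, and the bulky aluminium reagent must reach an axial oxygen next to the angular methyl. The fallback sets out from 7 and avoids the rearrangement. Wittig reaction with Ph3P=CHOMe (from the methoxymethylphosphonium chloride and KN(SiMe3)2) gives the enol ether F4. Aqueous HCl in THF hydrolyses it to the C4–H aldehyde F5, whose potassium enolate (t‑BuOK, THF) is methylated with MeI from the α face, the known outcome for C4 enolates of 10‑methyl‑trans‑decalins. This gives aldehyde 9, and NaBH4 reduction comes back to the route at 10.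

Step 2, the dienolate alkylation. Double alkylation, O‑ or γ‑alkylation and base damage to the enyne bromide can erode the yield. The fallback sets out from 2 and builds the enone by Stork–Danheiser transposition. Cyclohexane‑1,3‑dione is C‑alkylated with 2 (aqueous KOH, Cu powder) to the 2‑substituted dione F6. Treatment with HC(OMe)3, MeOH and TsOH gives the vinylogous ester F7. MeLi (2.2 equiv, the first equivalent being taken by the alkyne C–H) in THF at −78 °C, followed by 1 M HCl, comes back to the route at 4.

**Further compounds**

F1 | step 4 | silyl dienol ether of 5: 2-[(2Z,4E)-5-(tert-butyldimethylsilyloxy)-3-methylpenta-2,4-dien-1-yl]-3-methylcyclohex-2-en-1-one | CC1=C(C/C=C(C)\C=C\O[Si](C)(C)C(C)(C)C)C(=O)CCC1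
F2 | step 4 | racemic keto aldehyde (racemate of 6; same relative configuration) | O=CC1C(C)=CCC2C(=O)CCCC12C
F3 | step 4 | imidazolidine (aminal) of 6 with (1R,2R)-N,N'-dimethyl-1,2-diphenylethane-1,2-diamine | O=C1CCC[C@]2(C)[C@@H](C3N(C)[C@H](c4ccccc4)[C@@H](c4ccccc4)N3C)C(C)=CC[C@@H]12
F4 | step 7 | methyl enol ether of the homologated aldehyde: 4-(methoxymethylidene) derivative of 7 (E/Z mixture) | COC=C1CCC[C@]2(C)[C@@H](C=C)C(C)=CC[C@@H]12
F5 | step 7 | C4–H aldehyde: 4-formyl; 5α-H; 9β-vinyl; 10β-CH3 (4α-CHO epimer drawn; both epimers give the same enolate) | O=C[C@@H]1CCC[C@]2(C)[C@@H](C=C)C(C)=CC[C@@H]12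
F6 | step 2 | 2-[(2Z)-3-methylpent-2-en-4-yn-1-yl]cyclohexane-1,3-dione | O=C1CCCC(=O)C1C/C=C(C)\C#C
F7 | step 2 | 3-methoxy-2-[(2Z)-3-methylpent-2-en-4-yn-1-yl]cyclohex-2-en-1-one | COC1=C(C/C=C(C)\C#C)C(=O)CCC1
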